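## The problem

Integric acid is an eremophilane. A cyclohexane (ring A: C1–C5 and C10) is fused through C5–C10 to a cyclohexenone (ring B: C5–C10); the C9=C10 double bond sits at the ring fusion and is conjugated to the C8 ketone, and C11–C13 form a 2-formylvinyl arm on C7. Ring A carries three stereocenters on one face: the axial allylic C1 acyloxy group, the C4 carboxylic acid and the C5 methyl group are all cis. The vicinal tertiary/quaternary pair C4/C5 therefore has to be made in one event with absolute control. The two carbon substituents on C5 (methyl and C6) are of similar size, so C5 cannot be trusted to direct C1, and C1 needs reagent control. C7 is α to the ketone, equatorial and trans to the C5 methyl, so it can be left to thermodynamics; the C4′ methyl branch of the (2E,4S)-2,4-dimethyloct-2-enoyl group needs its own asymmetric step. The α-substituted acrolein, the β,γ-unsaturated ketone (C11=C13 can slip into conjugation with C8) and the γ-acyloxy enone will not tolerate base, nucleophiles or hydride once ring B exists, so the ester should be in place before that point and the acid and aldehyde should stay masked until the last step. The feature that makes the key step possible is that C8 is a lone carbonyl carbon between the sp2 carbon C9 and C7, whose arm ends in the C11=C13 exo-methylene: C8 can be carbon monoxide stitched between a C9 vinyl iodide and a C7=C11 allylsilane.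

## Retrosynthesis

**Unmasking, 41 from 40.** No skeletal bond is cut. The C4 acid is carried as a tert-butyl ester and C12 as a dimethyl acetal, and one aqueous acid treatment releases both. The neighbouring choices (late oxidation of a C12 alcohol, late acylation of C1) would put oxidant or base on the sensitive bicycle. The forward step only has to avoid moving C11=C13.

**Ring B, 40 from 38 and CO (39).** The C8–C9 and C7–C8 bonds are cut and C8 leaves as carbon monoxide. An aldol or annulation closure at C9–C10 would need a C10 ketone and would leave the arm to be attached afterwards to an enolizable C7. The carbonylative closure instead gives ring B, the enone, the C7 stereocenter and the exo-methylene together. The precursor 38 is monocyclic and already holds the side-chain ester. The forward reaction must insert CO before the vinyl–palladium cyclizes directly, add the acyl group 6-exo to a trisubstituted alkene and terminate by loss of silicon. 38 carries the acetal trans to C6, the geometry the olefination delivers; either alkene isomer should converge because C11 becomes sp3 on the way.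

**The arm, 38 from 36 and 15.** The C7=C11 bond is cut; 38 is the acetal of enal 37, made by Wittig olefination of aldehyde 36 with formyl ylide 15. An ester-level olefination would be better known but would need hydride reduction and reoxidation in the presence of the C1 ester. 15 brings C11, C12, C13 and silicon in one step at the aldehyde oxidation level. It comes from phosphonium salt 13, itself from 10 and 11.

**C7 and C9 adjustments, 36 from 32.** Aldehyde 36 comes from alcohol 35, obtained by hydroboration of the C5 vinyl group of 33. Vinyl iodide 33 comes from vinylsilane 32 by iododesilylation with retention. The iodination has to precede the arrival of the allylsilane, which would itself react with an iodonium source.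

**C1 ester and C1 configuration, 32 from 30 and 9.** The C1–O acyl bond is cut. Esterifying before ring B is closed keeps base and activated acylating agents away from the final enone. Alcohol 30 is traced to enone 29 by oxazaborolidine-catalysed reduction, which sets C1 under reagent control, and 29 to the epimeric alcohols 28.

**Ring A, 28 from 26.** The C1–C10 bond is cut to ynal 26. Nickel-catalysed reductive cyclization adds hydrogen and C1 to the same side of the alkyne, which places silicon (later iodine) cis to C5, the geometry the carbonylation needs. Olefination of a hindered C10 ketone could not guarantee this. The price is an uncontrolled C1, repaid in the previous paragraph. 26 comes from alcohol 25 and this from diene 23 by hydroboration of the less hindered alkene.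

**C4–C5, 23 from 20.** Ester 23 comes from acid 22, and the C4–C5 bond of 22 is cut by an Ireland–Claisen disconnection to allylic ester 20. The chair transition state sets the tertiary and the quaternary center together, which enolate alkylation or propargylic substitution next to a quaternary carbon would not do reliably. The three groups left on C5 are each latent functionality: alkynyl for C10=C9, vinyl for C6–C7, and the allyl group on C4 for C1–C3. A C2-symmetric boron controller supplies the absolute sense. 20 comes from enynol 18 and acid chloride 19, and 18 from commercial 16.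

**Side chain, 9 from 1 and 2.** The C2′=C3′ bond is cut to (S)-2-methylhexanal 7 and ylide 6; 7 comes from alcohol 5, made by auxiliary-controlled methylation (3 to 4) of the hexanoyl imide built from 1 and 2. Ester 8 is hydrolysed to 9.

## Roads not taken

**Alternative 1:** The C5–methyl bond is cut. Forward, BF3·OEt2 would open the 4α,5α-epoxy keto ester A1 at C5, the C10 methyl would migrate to C5 and loss of a C9 proton would give enone A2. The shift is stereospecific and biomimetic, it makes the quaternary center and the C9=C10 enone in one step, and A1 should be reachable from simple annulation chemistry, so the bicyclic core arrives in fewer steps than in the chosen plan. Its weakness for this target is what A2 lacks and what it has too much of: a tertiary C4 hydroxyl that must be removed with control of the C4 hydrogen next to a quaternary carbon, no C1 oxygen and no C7 arm. Both would have to be added to an enone that enolizes toward C7 and toward C1, and the C1 ester would have to be formed late on the sensitive bicycle. Ring contraction and simple elimination compete with the shift. The chosen plan is longer up to the cyclization precursor, but it puts the C4 hydrogen, the C1 ester and the arm in place before ring B exists.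

**Alternative 2:** The C3–C4 and C5–C10 bonds are cut. Forward, a chiral Lewis acid would promote the intramolecular Diels–Alder reaction of triene A3 to the trans-fused octalin A4. Both rings and the C4/C5 pair would be set catalytically, which is better than the stoichiometric boron controller of the chosen plan. The weak points are the dienophile, a β,β-disubstituted enoyl imide that must form a quaternary carbon and is among the least reactive partners for such catalysts, and the oxidation pattern of A4. C10 is sp3, so the C9=C10 double bond has to be introduced regioselectively next to a C8 ketone that also enolizes toward C7; the C1 enol ether has to become an axial alcohol; and the arm is still missing. The chosen plan gives up the catalytic ring construction in exchange for a ring B that is formed at its final oxidation level.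

**Alternative 3:** The C1–C10 bond is cut. Forward, a chiral triazolium-derived carbene would convert the aldehyde of the achiral dienone A5 into an acyl-anion equivalent that adds to one enone arm, giving the cis-fused diketone A6. This desymmetrization is well precedented and reaches the C5 quaternary center catalytically from an achiral precursor in one step, which the chosen plan cannot match. For this target, however, A6 carries C4 as a geminal diester, whose decarboxylation would set the C4 configuration without a controlling element. Its remaining enone is C6=C7–C8 and not C9=C10–C8, C10 is sp3, C1 is a ketone to be reduced to the axial alcohol, and the arm must still be attached at C7, now an enone α-carbon. The chosen plan sets C4 together with C5 and places each double bond where the target has it.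

Key step: step 23

Assumption: the (4R,5R)-configured bromodiazaborolidine is taken to deliver the (2S,3R) acid 22; if the first run shows the opposite sense, its (4S,5S) antipode, from the equally available antipodal diamine, is used without other change.

## Route

Atom labels C1–C13 in the Why lines follow the eremophilane numbering used above.

Step 1
Reactants: 1 (S)-4-benzyloxazolidin-2-one; 2 hexanoyl chloride
Product: 3 (S)-4-benzyl-3-hexanoyloxazolidin-2-one
Conditions: n-BuLi, THF, −78 °C; then 2, −78 → 0 °C
Reagents that add atoms: none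
Why: N-acylation of the lithiated oxazolidinone, a standard entry to an acyl imide; the auxiliary stereocenter is untouched.

Step 2
Reactants: 3 (S)-4-benzyl-3-hexanoyloxazolidin-2-one
Product: 4 (S)-4-benzyl-3-[(S)-2-methylhexanoyl]oxazolidin-2-one
Conditions: NaN(SiMe3)2, THF, −78 °C; MeI, −78 → −40 °C
Reagents that add atoms: iodomethane, CI
Why: Evans asymmetric alkylation: the chelated (Z)-sodium enolate should be methylated on the face away from the benzyl group, which sets the (S) methyl branch of the side chain.

Step 3
Reactants: 4 (S)-4-benzyl-3-[(S)-2-methylhexanoyl]oxazolidin-2-one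
Product: 5 (S)-2-methylhexan-1-ol
Conditions: LiBH4, MeOH (1 equiv), Et2O, 0 °C
Reagents that add atoms: none
Why: Reductive cleavage of the imide at the exocyclic carbonyl; the α-stereocenter is not enolized and auxiliary 1 is recovered.

Step 4
Reactants: 5 (S)-2-methylhexan-1-ol; 6 ethyl 2-(triphenyl-λ5-phosphanylidene)propanoate
Product: 8 ethyl (2E,4S)-2,4-dimethyloct-2-enoate, via (S)-2-methylhexanal 7 (not isolated)
Conditions: PhI(OAc)2, 2,2,6,6-tetramethylpiperidin-1-oxyl (cat.), CH2Cl2, rt; then 6, rt → 40 °C
Reagents that add atoms: none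
Why: Nitroxyl-catalysed oxidation followed in the same flask by Wittig olefination with a stabilized α-branched ylide, which should give the (E)-trisubstituted enoate; the epimerizable aldehyde 7 is consumed as it forms.

Step 5
Reactants: 8 ethyl (2E,4S)-2,4-dimethyloct-2-enoate
Product: 9 (2E,4S)-2,4-dimethyloct-2-enoic acid
Conditions: LiOH, THF/MeOH/H2O, rt → 40 °C; then 1 M HCl
Reagents that add atoms: lithium hydroxide, [Li+].[OH-]
Why: Saponification; hydroxide is too weak a base to deprotonate the γ-position, so the C4′ center and the (E)-alkene should be retained.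

Step 6
Reactants: 10 methyltriphenylphosphonium bromide; 11 (iodomethyl)trimethylsilane
Product: 13 triphenyl[2-(trimethylsilyl)ethyl]phosphonium iodide, via methylidenetriphenylphosphorane 12 (not isolated)
Conditions: n-BuLi, THF, 0 °C; then 11, 0 °C → rt
Reagents that add atoms: none
Why: C-alkylation of a non-stabilized phosphorus ylide by a primary iodide gives the homologous phosphonium salt.

Step 7
Reactants: 13 triphenyl[2-(trimethylsilyl)ethyl]phosphonium iodide
Product: 15 2-(triphenyl-λ5-phosphanylidene)-3-(trimethylsilyl)propanal, via triphenyl[2-(trimethylsilyl)ethylidene]phosphorane 14 (not isolated)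
Conditions: KOtBu, THF, 0 °C; then HCO2Et, 0 °C → rt
Reagents that add atoms: ethyl formate, CCOC=O
Why: C-formylation of an alkylidene phosphorane by a formate ester (the ethoxide set free removes the last α-proton) should give the stabilized α-formyl ylide, the silylmethyl homologue of the common 2-(triphenylphosphoranylidene)propanal.

Step 8
Reactants: 16 (Z)-3-methylpent-2-en-4-yn-1-ol
Product: 18 (Z)-3-methyl-5-(trimethylsilyl)pent-2-en-4-yn-1-ol, via O,C-bis(trimethylsilyl) derivative 17 (not isolated)
Conditions: EtMgBr (2.2 equiv), THF, 0 °C → rt; Me3SiCl (2.3 equiv); then 1 M HCl, rt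
Reagents that add atoms: chlorotrimethylsilane, C[Si](C)(C)Cl
Why: Double deprotonation (alkoxide and acetylide), silylation of both sites and selective acid hydrolysis of the labile O–Si bond leave the C-silylated enynol; the (Z)-alkene is not involved.

Step 9
Reactants: 18 (Z)-3-methyl-5-(trimethylsilyl)pent-2-en-4-yn-1-ol; 19 pent-4-enoyl chloride
Product: 20 (Z)-3-methyl-5-(trimethylsilyl)pent-2-en-4-yn-1-yl pent-4-enoate
Conditions: pyridine, 4-(dimethylamino)pyridine (cat.), CH2Cl2, 0 °C → rt
Reagents that add atoms: none
Why: Acylation of a primary allylic alcohol with an acid chloride.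

Step 10
Reactants: 20 (Z)-3-methyl-5-(trimethylsilyl)pent-2-en-4-yn-1-yl pent-4-enoate
Product: 22 (2S,3R)-3-ethenyl-3-methyl-2-(prop-2-en-1-yl)-5-(trimethylsilyl)pent-4-ynoic acid, via boron enolate 21 (not isolated)
Conditions: (4R,5R)-2-bromo-1,3-bis{[3,5-bis(trifluoromethyl)phenyl]sulfonyl}-4,5-diphenyl-1,3,2-diazaborolidine [from the (1R,2R)-bis-sulfonamide and BBr3, CH2Cl2], Et3N, toluene/hexane, −78 °C; then −20 °C, 14 d; aq. work-up
Reagents that add atoms: (4R,5R)-2-bromo-1,3-bis{[3,5-bis(trifluoromethyl)phenyl]sulfonyl}-4,5-diphenyl-1,3,2-diazaborolidine, BrB1N(S(=O)(=O)c2cc(cc(c2)C(F)(F)F)C(F)(F)F)[C@H](c2ccccc2)[C@@H](c2ccccc2)N1S(=O)(=O)c1cc(cc(c1)C(F)(F)F)C(F)(F)F (its boron group is carried only by intermediate 21)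
Why: Enantioselective Ireland–Claisen rearrangement through a chiral boron ketene acetal: Et3N in a non-polar medium should give the enolate with O–B trans to the alkyl chain, and the chair transition state then places the slim alkynyl group axial and the methyl group equatorial on the (Z)-alkene terminus, which sets C4 and C5 (2S,3R in 22) with the relative configuration of the target. The C2-symmetric sulfonamide ligand on boron selects the enolate face and so the absolute sense.

Step 11
Reactants: 22 (2S,3R)-3-ethenyl-3-methyl-2-(prop-2-en-1-yl)-5-(trimethylsilyl)pent-4-ynoic acid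
Product: 23 tert-butyl (2S,3R)-3-ethenyl-3-methyl-2-(prop-2-en-1-yl)-5-(trimethylsilyl)pent-4-ynoate
Conditions: tert-butyl 2,2,2-trichloroacetimidate, BF3·OEt2 (cat.), CH2Cl2/cyclohexane, rt
Reagents that add atoms: tert-butyl 2,2,2-trichloroacetimidate, CC(C)(C)OC(=N)C(Cl)(Cl)Cl
Why: O-alkylation of the acid by the imidate is insensitive to the hindrance around the carboxyl group, and C4 is not enolized.

Step 12
Reactants: 23 tert-butyl (2S,3R)-3-ethenyl-3-methyl-2-(prop-2-en-1-yl)-5-(trimethylsilyl)pent-4-ynoate
Product: 25 tert-butyl (2S,3R)-3-ethenyl-2-(3-hydroxypropyl)-3-methyl-5-(trimethylsilyl)pent-4-ynoate, via B-alkyl-9-BBN adduct 24 (not isolated)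
Conditions: 9-borabicyclo[3.3.1]nonane (1.05 equiv), THF, 0 °C → rt; then NaBO3·4H2O, H2O, rt
Reagents that add atoms: 9-borabicyclo[3.3.1]nonane, [H]B1C2CCCC1CCC2 (boron only in intermediate 24); sodium perborate, [Na+].[Na+].O[B-]1(O)OO[B-](O)(O)OO1
Why: Hydroboration–oxidation with a bulky dialkylborane should select the unhindered allyl terminus (future C1) over the vinyl group on the quaternary carbon and over the doubly shielded silylalkyne; perborate is mild enough for the alkynylsilane.

Step 13
Reactants: 25 tert-butyl (2S,3R)-3-ethenyl-2-(3-hydroxypropyl)-3-methyl-5-(trimethylsilyl)pent-4-ynoate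
Product: 26 tert-butyl (2S,3R)-3-ethenyl-3-methyl-2-(3-oxopropyl)-5-(trimethylsilyl)pent-4-ynoate
Conditions: Dess–Martin periodinane, NaHCO3, CH2Cl2, rt
Reagents that add atoms: none
Why: Dess–Martin oxidation of a primary alcohol under buffered, non-epimerizing conditions.

Step 14
Reactants: 26 tert-butyl (2S,3R)-3-ethenyl-3-methyl-2-(3-oxopropyl)-5-(trimethylsilyl)pent-4-ynoate
Product: 28 tert-butyl (1S,2R,3E,4RS)-2-ethenyl-4-hydroxy-2-methyl-3-[(trimethylsilyl)methylidene]cyclohexane-1-carboxylate, via triethylsilyl ether 27 (not isolated)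
Conditions: Ni(cod)2 (10 mol%), PBu3 (20 mol%), Et3SiH, THF, 0 °C → rt; then Bu4NF, THF, rt
Reagents that add atoms: triethylsilane, CC[SiH](CC)CC (silicon only in intermediate 27; the product keeps its hydride on C9)
Why: Nickel-catalysed reductive cyclization of an ynal: oxidative cyclization of aldehyde and alkyne on zerovalent nickel forms the C1–C10 bond and ring A, and silane cleavage delivers hydrogen to C9 on the side of C1, so silicon ends cis to C5 (E). The quaternary propargylic carbon favours ring closure; C1 is expected as a mixture of epimers, which is of no consequence because step 15 removes this center.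

Step 15
Reactants: 28 tert-butyl (1S,2R,3E,4RS)-2-ethenyl-4-hydroxy-2-methyl-3-[(trimethylsilyl)methylidene]cyclohexane-1-carboxylate
Product: 29 tert-butyl (1S,2R,3E)-2-ethenyl-2-methyl-4-oxo-3-[(trimethylsilyl)methylidene]cyclohexane-1-carboxylate
Conditions: Dess–Martin periodinane, NaHCO3, CH2Cl2, 0 °C → rt
Reagents that add atoms: none
Why: Oxidation of both allylic alcohol epimers to one enone under neutral conditions that should leave the alkene geometry alone.

Step 16
Reactants: 29 tert-butyl (1S,2R,3E)-2-ethenyl-2-methyl-4-oxo-3-[(trimethylsilyl)methylidene]cyclohexane-1-carboxylate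
Product: 30 tert-butyl (1S,2R,3E,4R)-2-ethenyl-4-hydroxy-2-methyl-3-[(trimethylsilyl)methylidene]cyclohexane-1-carboxylate
Conditions: (S)-1-methyl-3,3-diphenyltetrahydro-1H,3H-pyrrolo[1,2-c][1,3,2]oxazaborole [(S)-Me-CBS, 20 mol%], catecholborane, toluene, −78 °C
Reagents that add atoms: none
Why: Corey–Bakshi–Shibata reduction of an enone: the fully substituted alkylidene carbon C10 acts as the large group and the ring CH2 as the small one, so the (S)-catalyst should deliver hydride to give the (R)-carbinol at C1 (oxygen cis to the C5 methyl) under reagent control. At −78 °C uncatalysed conjugate reduction and hydroboration of the vinyl group by catecholborane should not compete.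

Step 17
Reactants: 30 tert-butyl (1S,2R,3E,4R)-2-ethenyl-4-hydroxy-2-methyl-3-[(trimethylsilyl)methylidene]cyclohexane-1-carboxylate; 9 (2E,4S)-2,4-dimethyloct-2-enoic acid
Product: 32 tert-butyl (1S,2R,3E,4R)-4-{[(2E,4S)-2,4-dimethyloct-2-enoyl]oxy}-2-ethenyl-2-methyl-3-[(trimethylsilyl)methylidene]cyclohexane-1-carboxylate, via mixed anhydride 31 (not isolated)
Conditions: 9, 2,4,6-trichlorobenzoyl chloride, Et3N, THF, rt; then 30, 4-(dimethylamino)pyridine, toluene, rt → 40 °C
Reagents that add atoms: 2,4,6-trichlorobenzoyl chloride, O=C(Cl)c1c(Cl)cc(Cl)cc1Cl (its acyl group is carried only by intermediate 31)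
Why: Yamaguchi esterification, suited to hindered secondary alcohols and α,β-unsaturated acids; acylation occurs at oxygen with retention at C1.

Step 18
Reactants: 32 tert-butyl (1S,2R,3E,4R)-4-{[(2E,4S)-2,4-dimethyloct-2-enoyl]oxy}-2-ethenyl-2-methyl-3-[(trimethylsilyl)methylidene]cyclohexane-1-carboxylate
Product: 33 tert-butyl (1S,2R,3E,4R)-4-{[(2E,4S)-2,4-dimethyloct-2-enoyl]oxy}-2-ethenyl-3-(iodomethylidene)-2-methylcyclohexane-1-carboxylate
Conditions: N-iodosuccinimide, MeCN/ClCH2CN (4:1), 0 °C → rt, dark
Reagents that add atoms: N-iodosuccinimide, O=C1CCC(=O)N1I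
Why: Iododesilylation of a vinylsilane with retention of geometry (ipso attack, β-silyl cation, loss of silicon), so iodine ends cis to C5. The β-silicon effect makes the vinylsilane far more reactive than the monosubstituted vinyl group or the electron-poor enoate; the step is placed before any allylsilane is present.

Step 19
Reactants: 33 tert-butyl (1S,2R,3E,4R)-4-{[(2E,4S)-2,4-dimethyloct-2-enoyl]oxy}-2-ethenyl-3-(iodomethylidene)-2-methylcyclohexane-1-carboxylate
Product: 35 tert-butyl (1S,2R,3E,4R)-4-{[(2E,4S)-2,4-dimethyloct-2-enoyl]oxy}-2-(2-hydroxyethyl)-3-(iodomethylidene)-2-methylcyclohexane-1-carboxylate, via B-alkyl-9-BBN adduct 34 (not isolated)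
Conditions: 9-borabicyclo[3.3.1]nonane (2 equiv), THF, rt → 45 °C; then NaBO3·4H2O, H2O, rt
Reagents that add atoms: 9-borabicyclo[3.3.1]nonane, [H]B1C2CCCC1CCC2 (boron only in intermediate 34); sodium perborate, [Na+].[Na+].O[B-]1(O)OO[B-](O)(O)OO1
Why: Anti-Markovnikov hydroboration–oxidation of the only monosubstituted alkene; the trisubstituted vinyl iodide, the conjugated enoate and both esters are inert to this borane, and perborate spares the esters.

Step 20
Reactants: 35 tert-butyl (1S,2R,3E,4R)-4-{[(2E,4S)-2,4-dimethyloct-2-enoyl]oxy}-2-(2-hydroxyethyl)-3-(iodomethylidene)-2-methylcyclohexane-1-carboxylate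
Product: 36 tert-butyl (1S,2R,3E,4R)-4-{[(2E,4S)-2,4-dimethyloct-2-enoyl]oxy}-3-(iodomethylidene)-2-methyl-2-(2-oxoethyl)cyclohexane-1-carboxylate
Conditions: Dess–Martin periodinane, NaHCO3, CH2Cl2, 0 °C → rt
Reagents that add atoms: none
Why: Dess–Martin oxidation to the C7 aldehyde; no other oxidizable group is present.

Step 21
Reactants: 36 tert-butyl (1S,2R,3E,4R)-4-{[(2E,4S)-2,4-dimethyloct-2-enoyl]oxy}-3-(iodomethylidene)-2-methyl-2-(2-oxoethyl)cyclohexane-1-carboxylate; 15 2-(triphenyl-λ5-phosphanylidene)-3-(trimethylsilyl)propanal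
Product: 37 tert-butyl (1S,2R,3E,4R)-4-{[(2E,4S)-2,4-dimethyloct-2-enoyl]oxy}-2-[(2Z)-3-formyl-4-(trimethylsilyl)but-2-en-1-yl]-3-(iodomethylidene)-2-methylcyclohexane-1-carboxylate
Conditions: toluene, 90 °C
Reagents that add atoms: none
Why: Wittig olefination with a stabilized α-formyl ylide, which reacts with the aldehyde only and should place the formyl group trans to C6 (Z by the sequence rules because CH2Si outranks CHO). The whole arm (C11, C12, C13, silicon) arrives at the aldehyde oxidation level, so no hydride reagent meets the C1 ester.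

Step 22
Reactants: 37 tert-butyl (1S,2R,3E,4R)-4-{[(2E,4S)-2,4-dimethyloct-2-enoyl]oxy}-2-[(2Z)-3-formyl-4-(trimethylsilyl)but-2-en-1-yl]-3-(iodomethylidene)-2-methylcyclohexane-1-carboxylate
Product: 38 tert-butyl (1S,2R,3E,4R)-2-[(2Z)-3-(dimethoxymethyl)-4-(trimethylsilyl)but-2-en-1-yl]-4-{[(2E,4S)-2,4-dimethyloct-2-enoyl]oxy}-3-(iodomethylidene)-2-methylcyclohexane-1-carboxylate
Conditions: HC(OMe)3, MeOH, pyridinium p-toluenesulfonate (cat.), rt
Reagents that add atoms: trimethyl orthoformate, COC(OC)OC; methanol, CO
Why: Acetalization of an enal under weak acid catalysis with orthoformate as water scavenger; this acid is too weak to protodesilylate the allylsilane or to cleave the esters, and the acetal turns the alkene from an electron-poor enal into an electron-rich allylsilane.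

Step 23
Reactants: 38 tert-butyl (1S,2R,3E,4R)-2-[(2Z)-3-(dimethoxymethyl)-4-(trimethylsilyl)but-2-en-1-yl]-4-{[(2E,4S)-2,4-dimethyloct-2-enoyl]oxy}-3-(iodomethylidene)-2-methylcyclohexane-1-carboxylate; 39 carbon monoxide
Product: 40 tert-butyl (1S,4R,7S,8aR)-7-(3,3-dimethoxyprop-1-en-2-yl)-4-{[(2E,4S)-2,4-dimethyloct-2-enoyl]oxy}-8a-methyl-6-oxo-1,2,3,4,6,7,8,8a-octahydronaphthalene-1-carboxylate
Conditions: Pd(PPh3)4 (10 mol%), CO (20 atm), Ag3PO4 (1 equiv), DMF, 70 °C
Reagents that add atoms: none
Why: Proposed new method: oxidative addition of zerovalent palladium into the C9–I bond and CO insertion should give an α,β-unsaturated acyl–palladium iodide, which Ag3PO4 turns into a more electrophilic cationic acyl complex by removing iodide. This should add syn and 6-exo-trig across the C7=C11 allylsilane, acyl carbon C8 to the γ-carbon C7 and palladium to C11, the regiochemistry that both the exo mode and the β-silicon effect favour, so that CO insertion makes C8–C9, the addition makes C7–C8 and ring B is closed. β-Silyl elimination from the tertiary alkyl–palladium should then release the C11=C13 exo-methylene, and silicon leaves as a silyl phosphate, which keeps iodotrimethylsilane away from the acetal and the tert-butyl ester. The closest known reactions are the carbonylative acylpalladation cyclizations of alkenyl iodides with a tethered alkene and the allylsilane-terminated intramolecular Heck reaction; their combination under CO on a trisubstituted allylsilane is untested. The one new stereocenter, C7, is set in a chair-like closure with the C7=C11 unit equatorial, away from the axial C5 methyl, and, being α to the C8 ketone, it can also equilibrate to this (7S) arrangement. CO pressure is needed so that CO insertion outruns direct 5-exo carbopalladation of the vinyl–palladium, and the silyl group together with the silver salt is needed so that termination is desilylative and not β-hydride loss toward C7 or C13. The much faster C–I insertion and the CO atmosphere should keep zerovalent palladium from ionizing the hindered allylic C1 ester.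

Step 24
Reactants: 40 tert-butyl (1S,4R,7S,8aR)-7-(3,3-dimethoxyprop-1-en-2-yl)-4-{[(2E,4S)-2,4-dimethyloct-2-enoyl]oxy}-8a-methyl-6-oxo-1,2,3,4,6,7,8,8a-octahydronaphthalene-1-carboxylate
Product: 41 integric acid, (1S,4R,7S,8aR)-4-{[(2E,4S)-2,4-dimethyloct-2-enoyl]oxy}-8a-methyl-6-oxo-7-(3-oxoprop-1-en-2-yl)-1,2,3,4,6,7,8,8a-octahydronaphthalene-1-carboxylic acid
Conditions: CF3CO2H/H2O (9:1), CH2Cl2, 0 °C → rt
Reagents that add atoms: water, O
Why: Acid hydrolysis of the dimethyl acetal and acidolysis of the tert-butyl ester in one operation; the C1 ester is spared because the carbocation it would leave is destabilized by the enone. Any C7 epimer should drain to the equatorial (7S) isomer through the enol; contact time is kept short so that C11=C13 does not move into conjugation.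

## Compound list

1 | (S)-4-benzyloxazolidin-2-one | O=C1OC[C@H](Cc2ccccc2)N1 | starting material
2 | hexanoyl chloride | CCCCCC(Cl)=O | starting material
3 | (S)-4-benzyl-3-hexanoyloxazolidin-2-one | O=C1OC[C@H](Cc2ccccc2)N1C(=O)CCCCC | intermediate
4 | (S)-4-benzyl-3-[(S)-2-methylhexanoyl]oxazolidin-2-one | O=C1OC[C@H](Cc2ccccc2)N1C(=O)[C@@H](C)CCCC | intermediate
5 | (S)-2-methylhexan-1-ol | OC[C@@H](C)CCCC | intermediate
6 | ethyl 2-(triphenyl-λ5-phosphanylidene)propanoate | CCOC(=O)C(C)=P(c1ccccc1)(c1ccccc1)c1ccccc1 | starting material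
7 | (S)-2-methylhexanal | O=C[C@@H](C)CCCC | intermediate (not isolated)
8 | ethyl (2E,4S)-2,4-dimethyloct-2-enoate | CCOC(=O)/C(C)=C/[C@@H](C)CCCC | intermediate
9 | (2E,4S)-2,4-dimethyloct-2-enoic acid | OC(=O)/C(C)=C/[C@@H](C)CCCC | intermediate
10 | methyltriphenylphosphonium bromide | C[P+](c1ccccc1)(c1ccccc1)c1ccccc1.[Br-] | starting material
11 | (iodomethyl)trimethylsilane | C[Si](C)(C)CI | starting material
12 | methylidenetriphenylphosphorane | C=P(c1ccccc1)(c1ccccc1)c1ccccc1 | intermediate (not isolated)
13 | triphenyl[2-(trimethylsilyl)ethyl]phosphonium iodide | C[Si](C)(C)CC[P+](c1ccccc1)(c1ccccc1)c1ccccc1.[I-] | intermediate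
14 | triphenyl[2-(trimethylsilyl)ethylidene]phosphorane | C[Si](C)(C)CC=P(c1ccccc1)(c1ccccc1)c1ccccc1 | intermediate (not isolated)
15 | 2-(triphenyl-λ5-phosphanylidene)-3-(trimethylsilyl)propanal | O=CC(C[Si](C)(C)C)=P(c1ccccc1)(c1ccccc1)c1ccccc1 | intermediate
16 | (Z)-3-methylpent-2-en-4-yn-1-ol | C#C/C(C)=C\CO | starting material
17 | trimethyl{[(Z)-3-methyl-5-(trimethylsilyl)pent-2-en-4-yn-1-yl]oxy}silane | C[Si](C)(C)C#C/C(C)=C\CO[Si](C)(C)C | intermediate (not isolated)
18 | (Z)-3-methyl-5-(trimethylsilyl)pent-2-en-4-yn-1-ol | C[Si](C)(C)C#C/C(C)=C\CO | intermediate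
19 | pent-4-enoyl chloride | C=CCCC(Cl)=O | starting material
20 | (Z)-3-methyl-5-(trimethylsilyl)pent-2-en-4-yn-1-yl pent-4-enoate | C=CCCC(=O)OC/C=C(/C)C#C[Si](C)(C)C | intermediate
21 | boron enolate of 20: ketene O-boryl O-allyl acetal with the B–O bond trans to the CH2CH=CH2 chain, boron being part of the (4R,5R)-1,3-bis{[3,5-bis(trifluoromethyl)phenyl]sulfonyl}-4,5-diphenyl-1,3,2-diazaborolidine ring | C=CC/C=C(/OB1N(S(=O)(=O)c2cc(cc(c2)C(F)(F)F)C(F)(F)F)[C@H](c2ccccc2)[C@@H](c2ccccc2)N1S(=O)(=O)c1cc(cc(c1)C(F)(F)F)C(F)(F)F)OC/C=C(/C)C#C[Si](C)(C)C | intermediate (not isolated)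
22 | (2S,3R)-3-ethenyl-3-methyl-2-(prop-2-en-1-yl)-5-(trimethylsilyl)pent-4-ynoic acid | OC(=O)[C@@H](CC=C)[C@@](C)(C=C)C#C[Si](C)(C)C | intermediate
23 | tert-butyl (2S,3R)-3-ethenyl-3-methyl-2-(prop-2-en-1-yl)-5-(trimethylsilyl)pent-4-ynoate | CC(C)(C)OC(=O)[C@@H](CC=C)[C@@](C)(C=C)C#C[Si](C)(C)C | intermediate
24 | tert-butyl (2S,3R)-2-[3-(9-borabicyclo[3.3.1]nonan-9-yl)propyl]-3-ethenyl-3-methyl-5-(trimethylsilyl)pent-4-ynoate | CC(C)(C)OC(=O)[C@@H](CCCB1C2CCCC1CCC2)[C@@](C)(C=C)C#C[Si](C)(C)C | intermediate (not isolated)
25 | tert-butyl (2S,3R)-3-ethenyl-2-(3-hydroxypropyl)-3-methyl-5-(trimethylsilyl)pent-4-ynoate | CC(C)(C)OC(=O)[C@@H](CCCO)[C@@](C)(C=C)C#C[Si](C)(C)C | intermediate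
26 | tert-butyl (2S,3R)-3-ethenyl-3-methyl-2-(3-oxopropyl)-5-(trimethylsilyl)pent-4-ynoate | CC(C)(C)OC(=O)[C@@H](CCC=O)[C@@](C)(C=C)C#C[Si](C)(C)C | intermediate
27 | tert-butyl (1S,2R,3E,4RS)-2-ethenyl-2-methyl-4-[(triethylsilyl)oxy]-3-[(trimethylsilyl)methylidene]cyclohexane-1-carboxylate (both epimers at the silyloxy carbon) | C[Si](C)(C)/C=C1/C(O[Si](CC)(CC)CC)CC[C@H](C(=O)OC(C)(C)C)[C@@]1(C)C=C | intermediate (not isolated)
28 | tert-butyl (1S,2R,3E,4RS)-2-ethenyl-4-hydroxy-2-methyl-3-[(trimethylsilyl)methylidene]cyclohexane-1-carboxylate (both epimers at the carbinol carbon) | C[Si](C)(C)/C=C1/C(O)CC[C@H](C(=O)OC(C)(C)C)[C@@]1(C)C=C | intermediate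
29 | tert-butyl (1S,2R,3E)-2-ethenyl-2-methyl-4-oxo-3-[(trimethylsilyl)methylidene]cyclohexane-1-carboxylate | C[Si](C)(C)/C=C1/C(=O)CC[C@H](C(=O)OC(C)(C)C)[C@@]1(C)C=C | intermediate
30 | tert-butyl (1S,2R,3E,4R)-2-ethenyl-4-hydroxy-2-methyl-3-[(trimethylsilyl)methylidene]cyclohexane-1-carboxylate | C[Si](C)(C)/C=C1/[C@H](O)CC[C@H](C(=O)OC(C)(C)C)[C@@]1(C)C=C | intermediate
31 | (2E,4S)-2,4-dimethyloct-2-enoic 2,4,6-trichlorobenzoic anhydride | O=C(OC(=O)/C(C)=C/[C@@H](C)CCCC)c1c(Cl)cc(Cl)cc1Cl | intermediate (not isolated)
32 | tert-butyl (1S,2R,3E,4R)-4-{[(2E,4S)-2,4-dimethyloct-2-enoyl]oxy}-2-ethenyl-2-methyl-3-[(trimethylsilyl)methylidene]cyclohexane-1-carboxylate | C[Si](C)(C)/C=C1/[C@H](OC(=O)/C(C)=C/[C@@H](C)CCCC)CC[C@H](C(=O)OC(C)(C)C)[C@@]1(C)C=C | intermediate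
33 | tert-butyl (1S,2R,3E,4R)-4-{[(2E,4S)-2,4-dimethyloct-2-enoyl]oxy}-2-ethenyl-3-(iodomethylidene)-2-methylcyclohexane-1-carboxylate | I/C=C1/[C@H](OC(=O)/C(C)=C/[C@@H](C)CCCC)CC[C@H](C(=O)OC(C)(C)C)[C@@]1(C)C=C | intermediate
34 | tert-butyl (1S,2R,3E,4R)-2-[2-(9-borabicyclo[3.3.1]nonan-9-yl)ethyl]-4-{[(2E,4S)-2,4-dimethyloct-2-enoyl]oxy}-3-(iodomethylidene)-2-methylcyclohexane-1-carboxylate | I/C=C1/[C@H](OC(=O)/C(C)=C/[C@@H](C)CCCC)CC[C@H](C(=O)OC(C)(C)C)[C@@]1(C)CCB1C2CCCC1CCC2 | intermediate (not isolated)
35 | tert-butyl (1S,2R,3E,4R)-4-{[(2E,4S)-2,4-dimethyloct-2-enoyl]oxy}-2-(2-hydroxyethyl)-3-(iodomethylidene)-2-methylcyclohexane-1-carboxylate | I/C=C1/[C@H](OC(=O)/C(C)=C/[C@@H](C)CCCC)CC[C@H](C(=O)OC(C)(C)C)[C@@]1(C)CCO | intermediate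
36 | tert-butyl (1S,2R,3E,4R)-4-{[(2E,4S)-2,4-dimethyloct-2-enoyl]oxy}-3-(iodomethylidene)-2-methyl-2-(2-oxoethyl)cyclohexane-1-carboxylate | I/C=C1/[C@H](OC(=O)/C(C)=C/[C@@H](C)CCCC)CC[C@H](C(=O)OC(C)(C)C)[C@@]1(C)CC=O | intermediate
37 | tert-butyl (1S,2R,3E,4R)-4-{[(2E,4S)-2,4-dimethyloct-2-enoyl]oxy}-2-[(2Z)-3-formyl-4-(trimethylsilyl)but-2-en-1-yl]-3-(iodomethylidene)-2-methylcyclohexane-1-carboxylate (formyl trans to the ring CH2) | I/C=C1/[C@H](OC(=O)/C(C)=C/[C@@H](C)CCCC)CC[C@H](C(=O)OC(C)(C)C)[C@@]1(C)C/C=C(/C=O)C[Si](C)(C)C | intermediate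
38 | tert-butyl (1S,2R,3E,4R)-2-[(2Z)-3-(dimethoxymethyl)-4-(trimethylsilyl)but-2-en-1-yl]-4-{[(2E,4S)-2,4-dimethyloct-2-enoyl]oxy}-3-(iodomethylidene)-2-methylcyclohexane-1-carboxylate (acetal carbon trans to the ring CH2) | I/C=C1/[C@H](OC(=O)/C(C)=C/[C@@H](C)CCCC)CC[C@H](C(=O)OC(C)(C)C)[C@@]1(C)C/C=C(/C(OC)OC)C[Si](C)(C)C | intermediate
39 | carbon monoxide | [C-]#[O+] | starting material
40 | tert-butyl (1S,4R,7S,8aR)-7-(3,3-dimethoxyprop-1-en-2-yl)-4-{[(2E,4S)-2,4-dimethyloct-2-enoyl]oxy}-8a-methyl-6-oxo-1,2,3,4,6,7,8,8a-octahydronaphthalene-1-carboxylate (integric acid tert-butyl ester dimethyl acetal) | C=C(C(OC)OC)[C@@H]1C[C@@]2(C)C(=CC1=O)[C@H](OC(=O)/C(C)=C/[C@@H](C)CCCC)CC[C@@H]2C(=O)OC(C)(C)C | intermediate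
41 | integric acid, (1S,4R,7S,8aR)-4-{[(2E,4S)-2,4-dimethyloct-2-enoyl]oxy}-8a-methyl-6-oxo-7-(3-oxoprop-1-en-2-yl)-1,2,3,4,6,7,8,8a-octahydronaphthalene-1-carboxylic acid | C=C(C=O)[C@@H]1C[C@@]2(C)C(=CC1=O)[C@H](OC(=O)/C(C)=C/[C@@H](C)CCCC)CC[C@@H]2C(=O)O | target

## Step count and least certain steps

Total step count: 24 (5 for acid 9, 2 for ylide 15, 17 on the main line). Longest linear sequence: 17 steps (steps 8–24, from 16).

**Step 23 (key step, Proposed new method).** Four things may go wrong:
- the vinyl–palladium may cyclize 5-exo before CO inserts, or CO pressure high enough to prevent this may block alkene coordination, so that the acyl–palladium is reduced or captured by adventitious nucleophiles;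
- termination may occur by β-hydride loss toward C7 or C13, or by loss of methoxide from the acetal, in place of desilylation;
- zerovalent palladium may ionize the allylic C1 ester;
- the phosphate base may move C11=C13 into conjugation.

Fallback by known chemistry, from 38 back to 40. Palladium-catalysed formylation of the vinyl iodide (Pd(PPh3)4, CO, Bu3SnH added slowly, THF, 50 °C) would give tert-butyl (1S,2R,3E,4R)-2-[(2Z)-3-(dimethoxymethyl)-4-(trimethylsilyl)but-2-en-1-yl]-4-{[(2E,4S)-2,4-dimethyloct-2-enoyl]oxy}-2-methyl-3-(2-oxoethylidene)cyclohexane-1-carboxylate F1. A fluoride-triggered intramolecular Hosomi–Sakurai addition of the allylsilane to this aldehyde (Bu4NF, THF) would then form C7–C8, close ring B and create C11=C13 in tert-butyl (1S,4R,8aR)-7-(3,3-dimethoxyprop-1-en-2-yl)-4-{[(2E,4S)-2,4-dimethyloct-2-enoyl]oxy}-6-hydroxy-8a-methyl-1,2,3,4,6,7,8,8a-octahydronaphthalene-1-carboxylate F2, a mixture at the two new centers. Dess–Martin oxidation of this allylic alcohol gives 40, in which C7 settles as before.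

**Step 10.** The enolate geometry or the facial control by the boron ligand may be incomplete on this enyne ester, which would erode the diastereomer and enantiomer ratios, and the rearrangement is slow at −20 °C. Fallback, from 20 back to 22: the classical Ireland–Claisen rearrangement (LDA, Me3SiCl, THF, −78 °C → rt), which passes through the kinetic silyl ketene acetal of the same geometry, would give racemic (2S*,3R*)-3-ethenyl-3-methyl-2-(prop-2-en-1-yl)-5-(trimethylsilyl)pent-4-ynoic acid F3. Resolution by crystallization of the 1-phenylethylammonium (2S,3R)-carboxylate F4 (from the amine enantiomer that delivers this acid as the less soluble salt) and acidification would return 22.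

**Step 12.** Hydroboration may not discriminate cleanly between the allyl terminus, the hindered vinyl group and the silylalkyne. Fallback, from 18 back to 25, with the C1 oxygen carried from the start: 5-[(tert-butyldimethylsilyl)oxy]pentanoic acid F5 (from δ-valerolactone by hydroxide opening and silylation) is coupled with 18 (carbodiimide, 4-(dimethylamino)pyridine) to give (Z)-3-methyl-5-(trimethylsilyl)pent-2-en-4-yn-1-yl 5-[(tert-butyldimethylsilyl)oxy]pentanoate F6. The same boron-mediated rearrangement gives (2S,3R)-2-{3-[(tert-butyldimethylsilyl)oxy]propyl}-3-ethenyl-3-methyl-5-(trimethylsilyl)pent-4-ynoic acid F7, the imidate gives its tert-butyl ester F8, and camphorsulfonic acid in MeOH releases alcohol 25.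

**Step 21.** The α-branched formyl ylide may olefinate the β-quaternary aldehyde too slowly, with thermal loss of material or further reaction of the enal. Fallback, from 36 back to 37, by a directed aldol condensation: N-cyclohexyl-3-(trimethylsilyl)propan-1-imine F9 (from 3-(trimethylsilyl)propanal and cyclohexylamine) is lithiated (LDA, THF, −78 °C) and added to 36. Hydrolytic work-up gives tert-butyl (1S,2R,3E,4R)-4-{[(2E,4S)-2,4-dimethyloct-2-enoyl]oxy}-2-[3-formyl-2-hydroxy-4-(trimethylsilyl)butyl]-3-(iodomethylidene)-2-methylcyclohexane-1-carboxylate F10, and dehydration (MsCl, Et3N) gives 37.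

**Step 24.** Strong aqueous acid may move the exo-methylene into conjugation with C8 or slowly cleave the allylic ester before the tert-butyl group is gone. Fallback, from 40 back to 41, in two separate mild operations: LiBF4 in wet MeCN hydrolyses only the acetal to integric acid tert-butyl ester F11, and ZnBr2 in CH2Cl2 then removes the tert-butyl group.

## Further compounds

F1 | step 23 | tert-butyl (1S,2R,3E,4R)-2-[(2Z)-3-(dimethoxymethyl)-4-(trimethylsilyl)but-2-en-1-yl]-4-{[(2E,4S)-2,4-dimethyloct-2-enoyl]oxy}-2-methyl-3-(2-oxoethylidene)cyclohexane-1-carboxylate | O=C/C=C1/[C@H](OC(=O)/C(C)=C/[C@@H](C)CCCC)CC[C@H](C(=O)OC(C)(C)C)[C@@]1(C)C/C=C(/C(OC)OC)C[Si](C)(C)C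
F2 | step 23 | tert-butyl (1S,4R,8aR)-7-(3,3-dimethoxyprop-1-en-2-yl)-4-{[(2E,4S)-2,4-dimethyloct-2-enoyl]oxy}-6-hydroxy-8a-methyl-1,2,3,4,6,7,8,8a-octahydronaphthalene-1-carboxylate (mixture at C6 and C7) | C=C(C(OC)OC)C1C[C@@]2(C)C(=CC1O)[C@H](OC(=O)/C(C)=C/[C@@H](C)CCCC)CC[C@@H]2C(=O)OC(C)(C)C
F3 | step 10 | racemic (2S*,3R*)-3-ethenyl-3-methyl-2-(prop-2-en-1-yl)-5-(trimethylsilyl)pent-4-ynoic acid (both enantiomers) | OC(=O)[C@@H](CC=C)[C@@](C)(C=C)C#C[Si](C)(C)C.OC(=O)[C@H](CC=C)[C@](C)(C=C)C#C[Si](C)(C)C
F4 | step 10 | 1-phenylethylammonium (2S,3R)-3-ethenyl-3-methyl-2-(prop-2-en-1-yl)-5-(trimethylsilyl)pent-4-ynoate (enantiopure amine, drawn without its configuration) | [O-]C(=O)[C@@H](CC=C)[C@@](C)(C=C)C#C[Si](C)(C)C.CC([NH3+])c1ccccc1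
F5 | step 12 | 5-[(tert-butyldimethylsilyl)oxy]pentanoic acid | CC(C)(C)[Si](C)(C)OCCCCC(=O)O
F6 | step 12 | (Z)-3-methyl-5-(trimethylsilyl)pent-2-en-4-yn-1-yl 5-[(tert-butyldimethylsilyl)oxy]pentanoate | CC(C)(C)[Si](C)(C)OCCCCC(=O)OC/C=C(/C)C#C[Si](C)(C)C
F7 | step 12 | (2S,3R)-2-{3-[(tert-butyldimethylsilyl)oxy]propyl}-3-ethenyl-3-methyl-5-(trimethylsilyl)pent-4-ynoic acid | OC(=O)[C@@H](CCCO[Si](C)(C)C(C)(C)C)[C@@](C)(C=C)C#C[Si](C)(C)C
F8 | step 12 | tert-butyl (2S,3R)-2-{3-[(tert-butyldimethylsilyl)oxy]propyl}-3-ethenyl-3-methyl-5-(trimethylsilyl)pent-4-ynoate | CC(C)(C)OC(=O)[C@@H](CCCO[Si](C)(C)C(C)(C)C)[C@@](C)(C=C)C#C[Si](C)(C)C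
F9 | step 21 | N-cyclohexyl-3-(trimethylsilyl)propan-1-imine | C[Si](C)(C)CCC=NC1CCCCC1
F10 | step 21 | tert-butyl (1S,2R,3E,4R)-4-{[(2E,4S)-2,4-dimethyloct-2-enoyl]oxy}-2-[3-formyl-2-hydroxy-4-(trimethylsilyl)butyl]-3-(iodomethylidene)-2-methylcyclohexane-1-carboxylate (diastereomers at the two new centers) | I/C=C1/[C@H](OC(=O)/C(C)=C/[C@@H](C)CCCC)CC[C@H](C(=O)OC(C)(C)C)[C@@]1(C)CC(O)C(C=O)C[Si](C)(C)C
F11 | step 24 | integric acid tert-butyl ester, tert-butyl (1S,4R,7S,8aR)-4-{[(2E,4S)-2,4-dimethyloct-2-enoyl]oxy}-8a-methyl-6-oxo-7-(3-oxoprop-1-en-2-yl)-1,2,3,4,6,7,8,8a-octahydronaphthalene-1-carboxylate | C=C(C=O)[C@@H]1C[C@@]2(C)C(=CC1=O)[C@H](OC(=O)/C(C)=C/[C@@H](C)CCCC)CC[C@@H]2C(=O)OC(C)(C)C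
A1 | alternative 1 | methyl 4α,5α-epoxy-10β-methyl-8-oxodecahydronaphthalene-4β-carboxylate (eudesmane numbering) | O=C1CC[C@@]2(O3)[C@@]3(C(=O)OC)CCC[C@]2(C)C1
A2 | alternative 1 | methyl 4α-hydroxy-5β-methyl-8-oxo-octal-9-ene-4-carboxylate (eremophilane numbering) | O=C1C=C2CCC[C@](O)(C(=O)OC)[C@@]2(C)CC1
A3 | alternative 2 | 3-{(2E,8Z)-6,6-(ethylenedioxy)-3-methyl-9-[(triisopropylsilyl)oxy]undeca-2,8,10-trienoyl}oxazolidin-2-one | O=C1OCCN1C(=O)/C=C(\C)CCC2(OCCO2)C/C=C(\O[Si](C(C)C)(C(C)C)C(C)C)C=C
A4 | alternative 2 | trans-fused octalin N-acyl oxazolidinone with the C1 triisopropylsilyl enol ether and the C8 dioxolane | C[C@]12CCC3(OCCO3)C[C@@H]1C(O[Si](C(C)C)(C(C)C)C(C)C)=CC[C@@H]2C(=O)N4CCOC4=O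
A5 | alternative 3 | dimethyl 2-(1-methyl-4-oxocyclohexa-2,5-dien-1-yl)-2-(3-oxopropyl)propanedioate | O=CCCC(C(=O)OC)(C(=O)OC)C1(C)C=CC(=O)C=C1
A6 | alternative 3 | dimethyl cis-8a-methyl-4,6-dioxo-3,4,4a,5,6,8a-hexahydronaphthalene-1,1(2H)-dicarboxylate | O=C1C=C[C@@]2(C)[C@@H](C1)C(=O)CCC2(C(=O)OC)C(=O)OC
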